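The O–CH2 unit of one tetrahydrofuran ring is read as formaldehyde, inserted between the benzylic ArCH carbon and the ring-fusion carbon that ends up carrying the hydroxyl group. The key step exploits the 1,3-relation of these two carbons: one stabilises a cation (guaiacyl donor), the other an enolate once it sits next to a lactone carbonyl, so both are held with the CH ring-fusion carbon as an aryl cyclopropane fused to a γ-lactone, made as one enantiomer from a (Z)-cinnamyl diazoacetate. Lewis acid catalysed (3+2) annulation with formaldehyde forms the CH2–C and O–CH(Ar) bonds in one operation. Enolate hydroxylation, aryllithium addition/reduction, cationic closure of the second ring and hydrogenolysis finish the synthesis.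

Key step: step 5

Assumption: compounds 1, 2 and 10 are taken as catalogue chemicals, and formaldehyde is charged as paraformaldehyde. The catalyst enantiomer in step 4 is chosen by analogy with simple cis-disubstituted allylic diazoacetates; its antipode would give the mirror-image series.

Step 1
Reactants: 1 4-(benzyloxy)-3-methoxybenzaldehyde; 2 methyl 2-[bis(2,2,2-trifluoroethoxy)phosphoryl]acetate
Product: 3 methyl (2Z)-3-[4-(benzyloxy)-3-methoxyphenyl]prop-2-enoate
Conditions: KHMDS, 18-crown-6, THF, −78 °C
Reagents that add atoms: none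
Why: Still–Gennari variant of the Horner–Wadsworth–Emmons olefination, in which the bis(trifluoroethyl) phosphonate eliminates fast from the kinetic adduct and should give the (Z)-enoate needed for a cis-cyclopropane.

Step 2
Reactants: 3 methyl (2Z)-3-[4-(benzyloxy)-3-methoxyphenyl]prop-2-enoate
Product: 4 (2Z)-3-[4-(benzyloxy)-3-methoxyphenyl]prop-2-en-1-ol
Conditions: DIBAL-H (2.2 equiv), CH2Cl2, −78 °C; Rochelle salt work-up
Reagents that add atoms: none
Why: DIBAL-H 1,2-reduction of the enoate at low temperature should give the allylic alcohol without touching the (Z)-alkene.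

Step 3
Reactants: 4 (2Z)-3-[4-(benzyloxy)-3-methoxyphenyl]prop-2-en-1-ol
Product: 6 (2Z)-3-[4-(benzyloxy)-3-methoxyphenyl]prop-2-en-1-yl diazoacetate, via bromoacetate 5 (not isolated)
Conditions: BrCH2COBr, NaHCO3, MeCN, 0 °C; then TsNHNHTs, DBU, THF, 0 °C
Reagents that add atoms: bromoacetyl bromide, BrCC(=O)Br; N,N'-ditosylhydrazine, Cc1ccc(cc1)S(=O)(=O)NNS(=O)(=O)c1ccc(C)cc1
Why: O-acylation, then diazo formation by N-alkylation of the ditosylhydrazine and base-induced loss of two sulfinates, under non-acidic conditions that should leave the (Z)-alkene alone.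

Step 4
Reactants: 6 (2Z)-3-[4-(benzyloxy)-3-methoxyphenyl]prop-2-en-1-yl diazoacetate
Product: 7 (1S,5R,6S)-6-[4-(benzyloxy)-3-methoxyphenyl]-3-oxabicyclo[3.1.0]hexan-2-one (aryl endo, cis to the lactone ring)
Conditions: Rh2(5R-MEPY)4 (1 mol %), CH2Cl2, reflux, slow addition of 6
Reagents that add atoms: none
Why: Rh(II)-carboxamidate-catalysed intramolecular cyclopropanation of an allylic diazoacetate, in which concerted carbene transfer keeps the (Z)-geometry (aryl cis to the lactone CH2) and the chiral ligand sphere should set both ring-fusion centres.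

Step 5
Reactants: 7 (1S,5R,6S)-6-[4-(benzyloxy)-3-methoxyphenyl]-3-oxabicyclo[3.1.0]hexan-2-one
Product: 8 (3aR,4S,6aR)-4-[4-(benzyloxy)-3-methoxyphenyl]tetrahydro-1H,3H-furo[3,4-c]furan-1-one
Conditions: (CH2O)n (5 equiv), Sc(OTf)3 (20 mol %), 4 Å MS, ClCH2CH2Cl, 25–45 °C
Reagents that add atoms: formaldehyde (charged as paraformaldehyde), C=O
Why: Proposed new method: Sc(OTf)3 on the lactone carbonyl polarises the cyclopropane bond between the α-carbon and the benzylic carbon of 7, the formaldehyde oxygen attacks the benzylic carbon from the side opposite to that bond, and the scandium enolate then adds through its α-carbon to the carbon of the resulting O-alkylated formaldehyde (oxocarbenium ion). The closest known reaction type is the Lewis acid catalysed (3+2) annulation of 2-arylcyclopropane-1,1-diesters with aldehydes to tetrahydrofurans; new here are the single, lactone-embedded acceptor and formaldehyde as partner, which the strongly donating 4-benzyloxy-3-methoxyphenyl group and the strain of the bicyclo[3.1.0] lactone should make up for. The tetrahydrofuran ring closes in a 5-(enolexo)-endo-trig attack on the oxocarbenium ion, the closure common to this annulation class. The CH ring-fusion centre set in step 4 is not touched and fixes the absolute configuration, the centre next to the carbonyl can only re-form cis-fused, and the benzylic centre is set by inversion, which turns the endo-aryl cis-cyclopropane into the exo-aryl (2,3-trans) tetrahydrofuran. If the opening instead goes through a free benzylic cation, closure with the aryl group on the convex face of the forming bicycle should lead to the same isomer. The step needs cleavage of the benzylic and not the other cyclopropane bond, secured by the aryl donor, and C–C closure at the enolate carbon in preference to attack of the oxocarbenium ion on the arene, secured by the higher nucleophilicity of the enolate and the five-membered transition state.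

Step 6
Reactants: 8 (3aR,4S,6aR)-4-[4-(benzyloxy)-3-methoxyphenyl]tetrahydro-1H,3H-furo[3,4-c]furan-1-one
Product: 9 (3aR,4S,6aS)-4-[4-(benzyloxy)-3-methoxyphenyl]-6a-hydroxytetrahydro-1H,3H-furo[3,4-c]furan-1-one
Conditions: KHMDS, THF, −78 °C; then 3-phenyl-2-(phenylsulfonyl)oxaziridine, −78 °C; aq NH4Cl
Reagents that add atoms: 3-phenyl-2-(phenylsulfonyl)oxaziridine, O=S(=O)(c1ccccc1)N1OC1c1ccccc1
Why: Enolate hydroxylation with an N-sulfonyloxaziridine, in which the bridgehead lactone enolate can only give the cis-fused carbinol (oxygen enters on the convex face) and loss of the β ring oxygen would be a disfavoured retro-5-endo-trig process.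

Step 7
Reactants: 9 (3aR,4S,6aS)-4-[4-(benzyloxy)-3-methoxyphenyl]-6a-hydroxytetrahydro-1H,3H-furo[3,4-c]furan-1-one; 10 1-(benzyloxy)-4-bromo-2-methoxybenzene
Product: 13 (3S,4R,5S)-5-[4-(benzyloxy)-3-methoxyphenyl]-3-{[4-(benzyloxy)-3-methoxyphenyl](hydroxy)methyl}-4-(hydroxymethyl)oxolan-3-ol (both carbinol epimers), via aryllithium 11 (not isolated), via hydroxy ketone 12 (not isolated)
Conditions: 10 (2.6 equiv), n-BuLi (2.5 equiv), THF, −78 °C; add 9, −78 °C; then MeOH, NaBH4, −78 → 0 °C; aq NH4Cl
Reagents that add atoms: none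
Why: Bromine–lithium exchange, 1,2-addition of the aryllithium to the lactone (one equivalent is spent on the tertiary hydroxyl; the lithium hemiketalate should resist a second addition) and borohydride reduction of the ring-opened aryl ketone in the same flask; the carbinol configuration is immaterial because step 8 passes through the benzylic cation.

Step 8
Reactants: 13 (3S,4R,5S)-5-[4-(benzyloxy)-3-methoxyphenyl]-3-{[4-(benzyloxy)-3-methoxyphenyl](hydroxy)methyl}-4-(hydroxymethyl)oxolan-3-ol
Product: 14 (1S,3aS,4R,6aR)-1,4-bis[4-(benzyloxy)-3-methoxyphenyl]tetrahydro-1H,3H-furo[3,4-c]furan-3a-ol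
Conditions: CSA (10 mol %), 4 Å MS, CH2Cl2, 0 °C
Reagents that add atoms: none
Why: Acid-catalysed SN1 cyclodehydration (5-exo-tet ether closure), in which the 4-benzyloxy-3-methoxybenzyl cation is trapped by the primary hydroxyl with the aryl group on the convex face, syn to the tertiary hydroxyl, so both carbinol epimers should converge on the exo,exo-furofuran.

Step 9
Reactants: 14 (1S,3aS,4R,6aR)-1,4-bis[4-(benzyloxy)-3-methoxyphenyl]tetrahydro-1H,3H-furo[3,4-c]furan-3a-ol
Product: 15 8-hydroxypinoresinol, (1S,3aS,4R,6aR)-1,4-bis(4-hydroxy-3-methoxyphenyl)tetrahydro-1H,3H-furo[3,4-c]furan-3a-ol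
Conditions: H2 (1 atm), 10% Pd/C, EtOAc–MeOH, rt, stopped at full conversion of 14
Reagents that add atoms: none
Why: Catalytic hydrogenolysis, in which the two aryl benzyl ethers should be cleaved faster than the dialkyl benzylic C–O bonds of the furofuran core.

Compound list
1 | 4-(benzyloxy)-3-methoxybenzaldehyde | O=Cc1ccc(OCc2ccccc2)c(OC)c1 | starting material
2 | methyl 2-[bis(2,2,2-trifluoroethoxy)phosphoryl]acetate | COC(=O)CP(=O)(OCC(F)(F)F)OCC(F)(F)F | starting material
3 | methyl (2Z)-3-[4-(benzyloxy)-3-methoxyphenyl]prop-2-enoate | COC(=O)/C=C\c1ccc(OCc2ccccc2)c(OC)c1 | intermediate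
4 | (2Z)-3-[4-(benzyloxy)-3-methoxyphenyl]prop-2-en-1-ol | OC/C=C\c1ccc(OCc2ccccc2)c(OC)c1 | intermediate
5 | (2Z)-3-[4-(benzyloxy)-3-methoxyphenyl]prop-2-en-1-yl bromoacetate | BrCC(=O)OC/C=C\c1ccc(OCc2ccccc2)c(OC)c1 | intermediate (not isolated)
6 | (2Z)-3-[4-(benzyloxy)-3-methoxyphenyl]prop-2-en-1-yl diazoacetate | [N-]=[N+]=CC(=O)OC/C=C\c1ccc(OCc2ccccc2)c(OC)c1 | intermediate
7 | (1S,5R,6S)-6-[4-(benzyloxy)-3-methoxyphenyl]-3-oxabicyclo[3.1.0]hexan-2-one | COc1cc([C@H]2[C@H]3COC(=O)[C@@H]23)ccc1OCc1ccccc1 | intermediate
8 | (3aR,4S,6aR)-4-[4-(benzyloxy)-3-methoxyphenyl]tetrahydro-1H,3H-furo[3,4-c]furan-1-one | COc1cc([C@H]2OC[C@@H]3C(=O)OC[C@H]23)ccc1OCc1ccccc1 | intermediate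
9 | (3aR,4S,6aS)-4-[4-(benzyloxy)-3-methoxyphenyl]-6a-hydroxytetrahydro-1H,3H-furo[3,4-c]furan-1-one | COc1cc([C@H]2OC[C@]3(O)C(=O)OC[C@H]23)ccc1OCc1ccccc1 | intermediate
10 | 1-(benzyloxy)-4-bromo-2-methoxybenzene | COc1cc(Br)ccc1OCc1ccccc1 | starting material
11 | [4-(benzyloxy)-3-methoxyphenyl]lithium | [Li]c1ccc(OCc2ccccc2)c(OC)c1 | intermediate (not isolated)
12 | [4-(benzyloxy)-3-methoxyphenyl]{(3S,4R,5S)-5-[4-(benzyloxy)-3-methoxyphenyl]-3-hydroxy-4-(hydroxymethyl)oxolan-3-yl}methanone | COc1cc([C@H]2OC[C@](O)(C(=O)c3ccc(OCc4ccccc4)c(OC)c3)[C@@H]2CO)ccc1OCc1ccccc1 | intermediate (not isolated)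
13 | (3S,4R,5S)-5-[4-(benzyloxy)-3-methoxyphenyl]-3-{[4-(benzyloxy)-3-methoxyphenyl](hydroxy)methyl}-4-(hydroxymethyl)oxolan-3-ol, both carbinol epimers | COc1cc([C@H]2OC[C@](O)(C(O)c3ccc(OCc4ccccc4)c(OC)c3)[C@@H]2CO)ccc1OCc1ccccc1 | intermediate
14 | (1S,3aS,4R,6aR)-1,4-bis[4-(benzyloxy)-3-methoxyphenyl]tetrahydro-1H,3H-furo[3,4-c]furan-3a-ol | COc1cc([C@H]2OC[C@]3(O)[C@@H](c4ccc(OCc5ccccc5)c(OC)c4)OC[C@H]23)ccc1OCc1ccccc1 | intermediate
15 | 8-hydroxypinoresinol, (1S,3aS,4R,6aR)-1,4-bis(4-hydroxy-3-methoxyphenyl)tetrahydro-1H,3H-furo[3,4-c]furan-3a-ol | COc1cc([C@H]2OC[C@]3(O)[C@@H](c4ccc(O)c(OC)c4)OC[C@H]23)ccc1O | target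

Total step count: 9. Longest linear sequence: 9 steps (1 to 15).

Steps most likely to fail

1. Step 5 (proposed new method). The single lactone carbonyl may not polarise the cyclopropane enough for ring opening. The cis-cyclopropane may also epimerise by reversible opening and then annulate with the wrong configuration at the benzylic carbon, or the O-alkylated formaldehyde may be intercepted by the electron-rich arene. The fallback uses known chemistry and sets out from alcohol 4. Acylation with methyl malonyl chloride gives the mixed malonate F1, and diazo transfer (p-ABSA, Et3N) gives the diazomalonate F2. Cu(I)–bis(oxazoline)-catalysed intramolecular cyclopropanation then gives the cyclopropane F3, which carries the lactone carbonyl and a methyl ester on the same carbon and so belongs to the gem-diacceptor class on which aldehyde (3+2) annulation is established. Sn(OTf)2-catalysed annulation with formaldehyde should give the furofuranone ester F4. Krapcho demethoxycarbonylation (LiCl, wet DMSO, heat) comes back to the route at 8, because protonation of the bridgehead enolate can only give the cis-fused lactone.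

2. Step 8. Capture of the benzylic cation may show poor facial selectivity, a pinacol-type 1,2-shift from the adjacent tertiary carbinol carbon may compete, or the benzylic ether already in place may ionise and lose its configuration. The fallback sets out from hydroxy lactone 9 and brings the aryl group in as a nucleophile. DIBAL-H reduction gives the lactol F5, and acetylation of the anomeric hydroxyl (Ac2O, pyridine) gives the lactol acetate F6. BF3·OEt2-promoted C-arylation of the derived bicyclic oxocarbenium ion with the potassium aryltrifluoroborate F7 (from the commercial boronic acid and KHF2) should take place on the convex face and comes back to the route at 14.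

3. Step 6. Enolisation at the bridgehead may be incomplete, the ring oxygen may be lost by β-elimination on warming, or the enolate may add to the sulfonimine by-product. The fallback sets out from 8. The enolate is trapped as the trimethylsilyl ketene acetal F8 (LDA, TMSCl, −78 °C), which is epoxidised with dimethyldioxirane (Rubottom oxidation) to the α-trimethylsiloxy lactone F9. Cleavage of the silyl ether with dilute acid comes back to the route at 9.

Further compounds
F1 | step 5 | (2Z)-3-[4-(benzyloxy)-3-methoxyphenyl]prop-2-en-1-yl methyl malonate | COC(=O)CC(=O)OC/C=C\c1ccc(OCc2ccccc2)c(OC)c1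
F2 | step 5 | (2Z)-3-[4-(benzyloxy)-3-methoxyphenyl]prop-2-en-1-yl methyl diazomalonate | COC(=O)C(=[N+]=[N-])C(=O)OC/C=C\c1ccc(OCc2ccccc2)c(OC)c1
F3 | step 5 | methyl 6-[4-(benzyloxy)-3-methoxyphenyl]-2-oxo-3-oxabicyclo[3.1.0]hexane-1-carboxylate, aryl cis to the lactone ring, same absolute sense as 7 | COc1cc([C@H]2[C@H]3COC(=O)[C@@]23C(=O)OC)ccc1OCc1ccccc1
F4 | step 5 | methyl 4-[4-(benzyloxy)-3-methoxyphenyl]-1-oxotetrahydro-1H,3H-furo[3,4-c]furan-6a-carboxylate, cis-fused, aryl exo | COc1cc([C@H]2OC[C@]3(C(=O)OC)C(=O)OC[C@H]23)ccc1OCc1ccccc1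
F5 | step 8 | 4-[4-(benzyloxy)-3-methoxyphenyl]tetrahydro-1H,3H-furo[3,4-c]furan-1,6a-diol (lactol of 9, anomers) | COc1cc([C@H]2OC[C@]3(O)C(O)OC[C@H]23)ccc1OCc1ccccc1
F6 | step 8 | 4-[4-(benzyloxy)-3-methoxyphenyl]-6a-hydroxytetrahydro-1H,3H-furo[3,4-c]furan-1-yl acetate (anomers) | COc1cc([C@H]2OC[C@]3(O)C(OC(C)=O)OC[C@H]23)ccc1OCc1ccccc1
F7 | step 8 | potassium [4-(benzyloxy)-3-methoxyphenyl]trifluoroborate | [K+].F[B-](F)(F)c1ccc(OCc2ccccc2)c(OC)c1
F8 | step 6 | trimethylsilyl ketene acetal of 8 | COc1cc([C@H]2OCC3=C(O[Si](C)(C)C)OC[C@H]23)ccc1OCc1ccccc1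
F9 | step 6 | 6a-trimethylsilyl ether of 9 | COc1cc([C@H]2OC[C@]3(O[Si](C)(C)C)C(=O)OC[C@H]23)ccc1OCc1ccccc1
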